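I started from the constants that the readings could give me for these flasks.

| flask | G | Q | remark | time |
|---|---|---|---|---|
| east | 0.30 M | 0.090 M | run made earlier |  |
| north-east | 0.42 M | 0.090 M | run made earlier |  |
| south-east | 0.66 M | 0.090 M | run made earlier |  |
| south-west | 0.30 M | 0.18 M | run made earlier |  |
| autumn | 0.30 M | 0.0900 M | everything together in a closed stirred flask, run for 1.0 h | 1.0 h |
| midnight | 0.30 M (fed, over 0.500 h) | 0.0900 M | a stirred flask in which G is dosed at a steady rate over 0.500 h without added volume, worked up at 1.0 h | 1.0 h |
| noon | 0.30 M | 0.0900 M | one stirred flow tank at steady state, fed with the mixture as stated, mean residence time 1.0 h |  |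

- east (time / min: E / %, Z / %, G / %): 10.0: 25, 8, 21; 20.0: 37, 21, 7; 30.0: 43, 27, 5; 40.0: 45, 30, 3; 50.0: 45, 32, 0; 60.0: 45, 28, 0
- north-east (time / min: E / %, Z / %, G / %): 3.00: 5, 0, 55; 5.00: 10, 4, 39; 8.00: 21, 9, 26; 12.0: 29, 18, 15; 20.0: 35, 31, 5; 40.0: 41, 39, 4
- south-east (time / min: E / %, Z / %, G / %): 6.00: 13, 9, 31; 12.0: 26, 26, 16; 20.0: 32, 37, 6; 25.0: 31, 42, 4; 30.0: 32, 47, 5; 40.0: 31, 50, 0
- south-west (time / min: E / %, Z / %, G / %): 8.00: 20, 6, 20; 15.0: 30, 11, 8; 20.0: 34, 13, 8; 30.0: 38, 17, 4; 40.0: 41, 21, 1

(standard deviation of a reading: 1.5 percentage points)

- percentages count the G that a species holds: one Z counts as two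
- the stated concentrations are those of everything mixed, before any reaction; amounts are the same in each set-up
- the feed brings no volume worth counting
- the earlier runs were made in a closed, stirred flask

- the set-up with the highest share of E in all that became E or Z, at the outlet or at the end ("none" if the first two lie within 2 percentage points) (autumn / midnight / noon / none)
- share of E in all that became E or Z, at the outlet or at the end, autumn
- share of E in all that became E or Z, at the outlet or at the end, midnight
- share of E in all that became E or Z, at the outlet or at the end, noon

One thing looked wrong. In the south-east run, from 20.0 min to 40.0 min, E read 32% and then 31%, while Z climbed from 37% to 50%. How could a product stand still while the next one grew? I supposed that each Z is one E joined to one G. A flat E is then a crossing, where E is made as fast as G eats it. Z would form at κ[G][E], with κ a rate constant, so I read κ between the first two readings of that run, using mean [G] and [E] and halving the rise in Z: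

κ = 0.468 L mol⁻¹ min⁻¹

The east run, with its different charge, read 0.499 L mol⁻¹ min⁻¹. Its first reading gave G a first-order loss constant k:

k = 0.156 min⁻¹

In the noon tank, with residence time τ, the outlet [Z] is κ[G][E]τ, where [G] is the outlet value:

[G] = 0.0289 M

N = 2κ[G]τ = 1.63

I called N the eating number, the counted Z per E at a tank outlet. The share of E (the selectivity) is then 1/(1+N), or 38.1% for noon. Autumn repeats the east run, whose last reading gives 61.6%, so I put noon lower. I set no number on midnight.

The forecast said 60%, 76% and 83%, with noon best, and where we differ is noon. Its ground for ranking noon first: “The flow tank has the lowest I, about 0.038 M”.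

Autumn gave 58.5%, midnight 55.6% and noon 40.5%, so autumn came first.

    G → D (k = 0.0940 min⁻¹)
    G ⇌ L (K = 0.620, k = 0.0830 min⁻¹)
    D → E (k = 0.270 min⁻¹)
    G + E → Z (k = 0.450 L mol⁻¹ min⁻¹)
    G + Q → X (k = 0.550 L mol⁻¹ min⁻¹)

The noon outlet held 9.09% of the G charged. With that G, N is 1.53 and the share 39.5%. For the same tank with a residence time of 3.00 h, my k and κ give [G] = 0.0103 M, N = 1.74 and a share of 36.5%; that tank gave 38.5%.

The numbers in the tables are simulated on assumed constants; noise was put on by code.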